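The numbers are assumed; the rest is arithmetic.

Late in a run, once every charge is in, substrate and coupling partner differ by 0.0100 M, and that small excess is where my ladder of times ends.

    substrate + coupling partner + catalyst → product + catalyst, rate k1*[substrate]*[coupling partner]*[catalyst]/(1 + ([substrate]/sat1)) (sat1 = 0.12 M, k1 = 1300 M⁻² h⁻¹)

| flask | substrate | coupling partner | catalyst | time | remark |
|---|---|---|---|---|---|
| eta | 0.10 M | 0.110 M (fed, over 4.0 d) | 0.20 mM | 5.0 d | all else is in the flask from the start; the feed brings no volume worth counting |
| alpha | 0.10 M | 0.110 M | 0.20 mM | 5.0 d | everything together at the start |
| gamma | 0.10 M (fed, over 4.0 d) | 0.110 M | 0.20 mM | 5.0 d | all else is in the flask from the start; the feed brings no volume worth counting |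

* which flask leads in amount of product, in percent of the substrate charged ("all alike" within 1.5 percentage points) (eta / alpha / gamma / all alike)
* how much product is there at the end, in percent of the substrate charged: eta
* how much product is there at the end, in percent of the substrate charged: alpha
* how much product is there at the end, in percent of the substrate charged: gamma

- The quantity I carry is the partner half-life, the time in which coupling partner halves at the full substrate charge, ln(2)·(1 + c(substrate)/sat)/(k·c(catalyst)·c(substrate)): 2.04 d. This treats coupling partner as pseudo-first-order, with substrate held near its charge.
- The next rung is the feed: 4.0 d is about twice the partner half-life, so I expect eta to consume coupling partner as it enters while a stock of it builds up. With the half-life held constant, c(coupling partner) in eta reaches 0.0601 M as the feed ends.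
- Then comes the run itself: decaying that stock for the last 1.00 d gives 67.2% product in eta. I commit to this as a high mark, since c(substrate) falls and the half-life lengthens as it does.
- The slowest rung is the tail: once c(substrate) has fallen well below both the excess and sat, substrate against that bare excess has a half-life of 11.1 d, longer than the run, so I expect substrate left at the end. I take my reckoning no further.
- The forecast differs from me on eta: it gives eta 57%, alpha 73% and gamma 60%, so alpha leads, and it says “batch wins despite the substrate saturation term”.
- The simulation gives eta 56.9%, alpha 73.1% and gamma 59.5%, so alpha leads, as forecast, and my eta figure stands 10 percentage points high.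
- In eta the half-life of coupling partner by the coupling step reads 2.5 d at 2.99 d, longer than 2.04 d but shorter than the feed time, and 59.9% of its charge stands in eta at 4.00 d.
- In the neighbour of eta with 5.0 × 10⁻⁵ M of catalyst, the partner half-life becomes 8.15 d, longer than the run. The same reckoning there gives 24.4%, and that flask holds 22.8% product.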